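**Plan**
1. The retrosynthesis first cuts the two C–prenyl bonds at the quaternary ring carbon C5, which returns the cyclohexadienone to an aromatic 7-acyl-2,3-dihydrobenzofuran-4,6-diol.
2. The dihydrofuran ring is then cut at C3–C3a and O1–C7a: C7a becomes the iodine-bearing carbon and C3a the free ortho carbon of an aryl iodide, and O1–C2–C3 becomes a terminal epoxide.
3. Enabling feature: the carbocycle has a single sp3 atom (C5), so it is a masked acylphloroglucinol. In the aromatic form the ring-fusion atoms C7a and C3a lie next to the acyl-bearing C7, giving an ipso carbon, one free ortho carbon and one blocked ortho carbon.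
4. Forward: the benzene ring comes from 1-iodo-3,5-dimethoxybenzene (acylation, exchange of O-protecting groups), the dihydrofuran ring is closed by a palladium/norbornene annulation with the epoxide, and debenzylation followed by a dearomatizing double prenylation finishes the route.
5. Stereochemistry: the single (R) centre comes from methyl (R)-glycidate and is never a reacting centre.

Key step: step 6

Remark on the chemistry: the target is an enolized β-triketone, so the route should deliver the tautomeric mixture, of which the drawn hydrogen-bonded enol is one form.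

**Route**

Step 1
Reactants: 1 1-iodo-3,5-dimethoxybenzene; 2 3-methylbutanoyl chloride
Product: 3 1-(2-iodo-4,6-dimethoxyphenyl)-3-methylbutan-1-one
Conditions: AlCl3 (1.2 equiv), CH2Cl2, 0 °C; ice/1 M HCl
Reagents that add atoms: 3-methylbutanoyl chloride (2), CC(C)CC(Cl)=O
Why: Friedel–Crafts acylation should occur at the carbon para to one methoxy group and ortho to the other, which is less crowded than the carbon between the two methoxy groups, while the iodine-bearing carbon is meta to both donors and not prone to ipso attack.

Step 2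
Reactants: 3 1-(2-iodo-4,6-dimethoxyphenyl)-3-methylbutan-1-one
Product: 4 1-(2,4-dihydroxy-6-iodophenyl)-3-methylbutan-1-one
Conditions: BBr3 (3.5 equiv), CH2Cl2, −78 °C to rt; H2O
Reagents that add atoms: none
Why: BBr3 cleavage of aryl methyl ethers tolerates the ketone and the aryl iodide, and the iodine is meta to both hydroxyl groups, so acid-induced deiodination is not expected.

Step 3
Reactants: 4 1-(2,4-dihydroxy-6-iodophenyl)-3-methylbutan-1-one; 5 benzyl bromide
Product: 6 1-[2,4-bis(benzyloxy)-6-iodophenyl]-3-methylbutan-1-one
Conditions: BnBr (2.4 equiv), K2CO3 (3 equiv), DMF, 60 °C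
Reagents that add atoms: benzyl bromide (5), BrCc1ccccc1
Why: Williamson ether synthesis on both phenols gives protecting groups that survive the basic palladium step and can be removed by hydrogenolysis before any alkene is present.

Step 4
Reactants: 7 methyl (2R)-oxirane-2-carboxylate; 8 methylmagnesium chloride
Product: 9 2-[(2R)-oxiran-2-yl]propan-2-ol
Conditions: MeMgCl (2.2 equiv), THF, −78 to −20 °C; sat. aq NH4Cl
Reagents that add atoms: methylmagnesium chloride (8), C[Mg]Cl
Why: Double Grignard addition to the ester should be much faster at low temperature than uncatalysed opening of the oxirane; the stereocentre is not a reacting centre and keeps the (R) descriptor because CMe2OH takes the rank of the ester carbon.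

Step 5
Reactants: 9 2-[(2R)-oxiran-2-yl]propan-2-ol; 10 chlorotriethylsilane
Product: 11 triethyl({2-[(2R)-oxiran-2-yl]propan-2-yl}oxy)silane
Conditions: TESCl (1.5 equiv), imidazole (2.5 equiv), DMAP (0.1 equiv), DMF, rt
Reagents that add atoms: chlorotriethylsilane (10), CC[Si](Cl)(CC)CC
Why: Silylation of the tertiary alcohol under non-alkoxide conditions blocks Payne rearrangement and palladium alkoxide formation at this oxygen in the next step.

Step 6
Reactants: 6 1-[2,4-bis(benzyloxy)-6-iodophenyl]-3-methylbutan-1-one; 11 triethyl({2-[(2R)-oxiran-2-yl]propan-2-yl}oxy)silane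
Product: 13 1-[(2R)-4,6-bis(benzyloxy)-2-(2-hydroxypropan-2-yl)-2,3-dihydro-1-benzofuran-7-yl]-3-methylbutan-1-one, via triethylsilyl ether 12 (not isolated)
Conditions: Pd(OAc)2 (10 mol %), XPhos (20 mol %), potassium 5-norbornene-2-carboxylate (0.5 equiv), K2CO3 (2 equiv), 11 (2.5 equiv), NMP, 80 °C; then TBAF (3 equiv), THF, rt
Reagents that add atoms: none
Why: In this Catellani-type annulation zerovalent palladium inserts into the C–I bond of 6, norbornene carbopalladation and carbonate-assisted palladation of the one free ortho C–H give an aryl–norbornyl palladacycle, and this opens 11 by SN2 attack at its CH2 terminus to a tetravalent palladium alkoxide; reductive elimination then forms the aryl–CH2 bond, β-carbon elimination expels norbornene, and aryl C–O reductive elimination closes the ring. The closest known reaction type is the palladium/norbornene-catalysed ortho-alkylation/ipso-etherification of ortho-substituted aryl iodides with terminal epoxides to 2,3-dihydrobenzofurans. The dihydrofuran ring closes by intramolecular aryl C–O bond formation from a six-membered divalent oxapalladacycle, formally a 5-exo closure of the tethered alkoxide onto the ipso carbon, after the intermolecular C–C bond has been made. No stereocentre is created: C2 comes from 11 and none of its bonds is broken, so the (R) configuration is carried over unchanged. The step needs ortho-then-ipso site selectivity, secured by the isovaleryl group on the second ortho carbon (only one ortho C–H, and two ortho substituents after alkylation drive norbornene extrusion), terminal regioselectivity in the epoxide opening, secured by the bulky CMe2OSiEt3 group, and C–O reductive elimination ahead of β-hydride elimination, favoured by the bulky biaryl phosphine. Fluoride then removes the silyl group in the same flask.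

Step 7
Reactants: 13 1-[(2R)-4,6-bis(benzyloxy)-2-(2-hydroxypropan-2-yl)-2,3-dihydro-1-benzofuran-7-yl]-3-methylbutan-1-one
Product: 14 1-[(2R)-4,6-dihydroxy-2-(2-hydroxypropan-2-yl)-2,3-dihydro-1-benzofuran-7-yl]-3-methylbutan-1-one
Conditions: H2 (1 atm), 10% Pd/C, EtOAc/MeOH, rt
Reagents that add atoms: none
Why: Hydrogenolysis of the two benzyl aryl ethers should leave the hydrogen-bonded aryl ketone, the non-benzylic C2–O bond and the tertiary alcohol untouched.

Step 8
Reactants: 14 1-[(2R)-4,6-dihydroxy-2-(2-hydroxypropan-2-yl)-2,3-dihydro-1-benzofuran-7-yl]-3-methylbutan-1-one; 15 1-bromo-3-methylbut-2-ene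
Product: 16 (2R)-6-hydroxy-2-(2-hydroxypropan-2-yl)-7-(3-methylbutanoyl)-5,5-bis(3-methylbut-2-en-1-yl)-2,3-dihydro-1-benzofuran-4(5H)-one
Conditions: prenyl bromide (2.5 equiv), NaOMe (3 equiv), MeOH, 0 °C to rt; 1 M HCl
Reagents that add atoms: 1-bromo-3-methylbut-2-ene (15), CC(C)=CCBr
Why: Alkylative dearomatization of an acylphloroglucinol: C5 is the only unsubstituted ring carbon and lies between the two phenoxide oxygens, so both prenyl groups should enter there, the second one dearomatizing the ring; the C2 stereocentre is remote and not affected.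

**Compound list**
1 | 1-iodo-3,5-dimethoxybenzene | COc1cc(I)cc(OC)c1 | starting material
2 | 3-methylbutanoyl chloride | CC(C)CC(Cl)=O | starting material
3 | 1-(2-iodo-4,6-dimethoxyphenyl)-3-methylbutan-1-one | CC(C)CC(=O)c1c(I)cc(OC)cc1OC | intermediate
4 | 1-(2,4-dihydroxy-6-iodophenyl)-3-methylbutan-1-one | CC(C)CC(=O)c1c(I)cc(O)cc1O | intermediate
5 | benzyl bromide | BrCc1ccccc1 | starting material
6 | 1-[2,4-bis(benzyloxy)-6-iodophenyl]-3-methylbutan-1-one | CC(C)CC(=O)c1c(I)cc(OCc2ccccc2)cc1OCc1ccccc1 | intermediate
7 | methyl (2R)-oxirane-2-carboxylate | COC(=O)[C@H]1CO1 | starting material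
8 | methylmagnesium chloride | C[Mg]Cl | starting material
9 | 2-[(2R)-oxiran-2-yl]propan-2-ol | CC(C)(O)[C@H]1CO1 | intermediate
10 | chlorotriethylsilane | CC[Si](Cl)(CC)CC | starting material
11 | triethyl({2-[(2R)-oxiran-2-yl]propan-2-yl}oxy)silane | CC[Si](CC)(CC)OC(C)(C)[C@H]1CO1 | intermediate
12 | 1-[(2R)-4,6-bis(benzyloxy)-2-{2-[(triethylsilyl)oxy]propan-2-yl}-2,3-dihydro-1-benzofuran-7-yl]-3-methylbutan-1-one | CC(C)CC(=O)c1c(OCc2ccccc2)cc(OCc2ccccc2)c2c1O[C@@H](C(C)(C)O[Si](CC)(CC)CC)C2 | intermediate
13 | 1-[(2R)-4,6-bis(benzyloxy)-2-(2-hydroxypropan-2-yl)-2,3-dihydro-1-benzofuran-7-yl]-3-methylbutan-1-one | CC(C)CC(=O)c1c(OCc2ccccc2)cc(OCc2ccccc2)c2c1O[C@@H](C(C)(C)O)C2 | intermediate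
14 | 1-[(2R)-4,6-dihydroxy-2-(2-hydroxypropan-2-yl)-2,3-dihydro-1-benzofuran-7-yl]-3-methylbutan-1-one | CC(C)CC(=O)c1c(O)cc(O)c2c1O[C@@H](C(C)(C)O)C2 | intermediate
15 | 1-bromo-3-methylbut-2-ene | CC(C)=CCBr | starting material
16 | (2R)-6-hydroxy-2-(2-hydroxypropan-2-yl)-7-(3-methylbutanoyl)-5,5-bis(3-methylbut-2-en-1-yl)-2,3-dihydro-1-benzofuran-4(5H)-one | CC(C)=CCC1(CC=C(C)C)C(=O)C2=C(O[C@@H](C(C)(C)O)C2)C(C(=O)CC(C)C)=C1O | target

**Count**
Total steps: 8. Longest linear sequence: 6 steps (steps 1, 2, 3, 6, 7, 8).

**Steps most likely to fail**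

Step 6. Palladation of the only free ortho C–H, which is flanked by a benzyloxy group, may be too slow, so that norbornene-containing by-products, simple hydrodeiodination or β-hydride elimination of the palladium alkoxide take over. The fallback sets out from 6 and returns at 13, building the ring by a prenyl/epoxide sequence instead:
- Palladium-catalysed hydroxylation of the aryl iodide (Pd2(dba)3, tBuXPhos, KOH, dioxane/H2O, 100 °C) should give the phenol 1-[2,4-bis(benzyloxy)-6-hydroxyphenyl]-3-methylbutan-1-one F1.
- Tsuji–Trost O-alkylation with tert-butyl 2-methylbut-3-en-2-yl carbonate and Pd(PPh3)4 in THF should give the tertiary allyl ether 1-{2,4-bis(benzyloxy)-6-[(2-methylbut-3-en-2-yl)oxy]phenyl}-3-methylbutan-1-one F2.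
- Aromatic Claisen rearrangement (toluene, 110 °C) can only reach the one free ortho carbon and should give the ortho-prenyl phenol 1-[4,6-bis(benzyloxy)-2-hydroxy-3-(3-methylbut-2-en-1-yl)phenyl]-3-methylbutan-1-one F3.
- Shi epoxidation with the L-sorbose-derived enantiomer of the Shi ketone (KHSO5 as 2KHSO5·KHSO4·K2SO4, K2CO3, MeCN/dimethoxymethane/H2O, 0 °C) is expected to give the epoxide 1-[4,6-bis(benzyloxy)-3-{[(2S)-3,3-dimethyloxiran-2-yl]methyl}-2-hydroxyphenyl]-3-methylbutan-1-one F4.
- 5-exo-tet attack of the phenol oxygen on F4 with inversion (K2CO3, MeOH) should then give 13 with the (R) centre.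

Step 8. O-alkylation and arrest after the first C-prenylation may compete with the second, dearomatizing C-alkylation, and prenyl bromide may be consumed by solvolysis. The fallback sets out from 14 and returns at 16. It replaces the irreversible SN2 alkylation by a Tsuji–Trost prenylation with tert-butyl (3-methylbut-2-en-1-yl) carbonate and Pd(PPh3)4 in THF at 50 °C. Under these conditions O-prenyl ethers re-ionize and are returned to the pool, and attack at the less substituted allyl terminus should give the linear prenyl groups. The material should pass through the mono-C-prenyl phenol 1-[(2R)-4,6-dihydroxy-2-(2-hydroxypropan-2-yl)-5-(3-methylbut-2-en-1-yl)-2,3-dihydro-1-benzofuran-7-yl]-3-methylbutan-1-one F5, which can be isolated and resubmitted.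

Step 4. Opening of the oxirane by chloride or by the Grignard reagent may compete with addition to the ester, and the small, volatile, water-soluble product may be lost during isolation. The fallback sets out from 7 and returns at 9, masking the oxirane as a bromohydrin during the Grignard step:
- LiBr/AcOH in THF should open 7 at the CH2 terminus to methyl (2S)-3-bromo-2-hydroxypropanoate F6.
- MeMgCl (3.3 equiv, THF, −40 to 0 °C) should convert the ester into (2S)-1-bromo-3-methylbutane-2,3-diol F7.
- Brief treatment with K2CO3 in MeOH at 0 °C should close the secondary alkoxide onto the CH2Br group to give 9, with the stereocentre untouched throughout.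

**Further compounds**
F1 | step 6 | 1-[2,4-bis(benzyloxy)-6-hydroxyphenyl]-3-methylbutan-1-one | CC(C)CC(=O)c1c(O)cc(OCc2ccccc2)cc1OCc1ccccc1
F2 | step 6 | 1-{2,4-bis(benzyloxy)-6-[(2-methylbut-3-en-2-yl)oxy]phenyl}-3-methylbutan-1-one | CC(C)CC(=O)c1c(OC(C)(C)C=C)cc(OCc2ccccc2)cc1OCc1ccccc1
F3 | step 6 | 1-[4,6-bis(benzyloxy)-2-hydroxy-3-(3-methylbut-2-en-1-yl)phenyl]-3-methylbutan-1-one | CC(C)CC(=O)c1c(O)c(CC=C(C)C)c(OCc2ccccc2)cc1OCc1ccccc1
F4 | step 6 | 1-[4,6-bis(benzyloxy)-3-{[(2S)-3,3-dimethyloxiran-2-yl]methyl}-2-hydroxyphenyl]-3-methylbutan-1-one | CC(C)CC(=O)c1c(O)c(C[C@@H]2OC2(C)C)c(OCc2ccccc2)cc1OCc1ccccc1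
F5 | step 8 | 1-[(2R)-4,6-dihydroxy-2-(2-hydroxypropan-2-yl)-5-(3-methylbut-2-en-1-yl)-2,3-dihydro-1-benzofuran-7-yl]-3-methylbutan-1-one | CC(C)CC(=O)c1c(O)c(CC=C(C)C)c(O)c2c1O[C@@H](C(C)(C)O)C2
F6 | step 4 | methyl (2S)-3-bromo-2-hydroxypropanoate | COC(=O)[C@H](O)CBr
F7 | step 4 | (2S)-1-bromo-3-methylbutane-2,3-diol | CC(C)(O)[C@H](O)CBr
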